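All runs are calculated with made-up constants; scatter was added.

At 80.0 s, the last reading of the noon run, the racemic substrates have given 56.7% of product, and the flask asked about is that same run followed on to 3.0 min.

common to all: left-handed substrate 0.40 M; right-handed substrate 0.40 M
- noon: reagent 0.88 M; free catalyst 8 mM; racemization catalyst 4 mM; the very flask that is asked about, followed so far
- flask: reagent 0.880 M; free catalyst 8.0 mM; racemization catalyst 4.0 mM; time 3.0 min

noon run (percent of the left-handed substrate and right-handed substrate together charged)

| time / s | left-handed product / % | right-handed product / % |
|---|---|---|
| 20.0 | 32.8 | 14.9 |
| 40.0 | 34.8 | 17.0 |
| 50.0 | 37.7 | 17.4 |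
| 80.0 | 38.2 | 18.5 |

(each reading ± 0.5 percentage points)

- free catalyst is single-handed; left-handed substrate and right-handed substrate are mirror images of each other, charged as a racemate, each of them at the stated concentration
- an excess is the difference of the two amounts in percent of their sum
- an excess is below zero if the other one leads

1. left-handed product and right-handed product together, in percent of the left-handed substrate and right-handed substrate charged together, at 3.0 min
2. excess of left-handed product over right-handed product in the product at 3.0 min
3. whether the exchange between left-handed substrate and right-handed substrate keeps pace with the reaction: how far the product's excess at 3.0 min gets from its value without exchange to its value with instant exchange (above 80% keeps pace, below 20% hardly takes part, else lags behind)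

The quantity to carry is the turnover number, the moles of both products formed per mole of free catalyst charged: 56.7 as read at 80.0 s, which is less than the 100 turnovers the charged substrates allow. From 50.0 s to 80.0 s the products together gained 1.6 percentage points, with a scatter of 0.5 points per reading, so this reckoning holds the count and multiplies it by [free catalyst] over the substrates charged, which gives 56.7%, with the excess as last read, 34.7%.

The forecast, reasoning that “the catalyst is apparently dying or being tied up”, gives a little more product than this reckoning: 59%, an excess of 34%, and an exchange that hardly takes part.

The flask gives 56.8% and an excess of 34.7%, and its exchange hardly takes part, covering 10% of the way.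

    reagent + free catalyst + left-handed substrate → free catalyst + left-handed product (k = 19.0 M⁻² s⁻¹)
    reagent + free catalyst + right-handed substrate → free catalyst + right-handed product (k = 6.50 M⁻² s⁻¹)
    left-handed substrate + racemization catalyst ⇌ right-handed substrate + racemization catalyst, rate k3*[racemization catalyst]*[left-handed substrate] forward; the back reaction follows from the equilibrium constant (k = 3.80 M⁻¹ s⁻¹)
    2 racemization catalyst → spent catalyst A (k = 29.0 M⁻¹ s⁻¹)
    free catalyst → spent catalyst B (k = 0.00860 s⁻¹)
    reagent + free catalyst → spent catalyst C (k = 0.0950 M⁻¹ s⁻¹)

In this flask the count stands at 56.8 turnovers at 3.0 min, with free catalyst down to 0.0101% of its charge and spent catalyst B and spent catalyst C at 13.4% and 86.6%. At 0.0853 min in this flask the left-handed substrate goes to left-handed product 9.6 times as fast as it passes into right-handed substrate by the forward step alone, and by 1.50 min the step to left-handed product has behind it 99.6% of its turnover up to 3.0 min.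

For a neighbour flask charged with 0.0048 M of free catalyst, the other charges and the time held, the carried count gives an estimate of 34.0%. Its computed result is 41.4%, which is 69.0 turnovers, more per catalyst than the count carried over.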